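## Retrosynthetic overview

Locants: ring carbons C1–C10, with the oxirane on C1/C10 (C10 bears methyl C14), OH on C3, the E-alkene C4=C5 (C4 bears methyl C15), the isobutyrate on C6 and the lactone fusion at C7/C8; C11, C12 and C13 are the lactone α-carbon, carbonyl and exocyclic CH2.
1. Target 27 ⇐ 26 ⇐ 24 by desilylation and O6-acylation; 24 ⇐ 23 ⇐ 22 by oxidation at C6 and peripheral hydride delivery, which sets 6S.
2. Key disconnection C6–C7 of the ten-membered carbocycle: intramolecular Cr(II) (Nozaki–Hiyama–Kishi) allylation of an (E)-enal (C6) by a 3-(bromomethyl)butenolide. The enabling feature is the homoallylic array O–C6–C7–C11(=C13H2), in which C7 belongs both to the carbocycle and to the γ-lactone ring (O–C8–C7–C11–C12); the lactone can therefore be carried as a butenolide whose C7=C11 bond is transposed to C11=C13 when C7 bonds to C6.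
3. Seco precursor 20: butenolide by RCM of a 2-(bromomethyl)acrylate (C8 from (S)-epichlorohydrin); cis-oxirane by Shi epoxidation of the (Z)-C1=C10 alkene, itself from a Z-iodo-olefination and an alkenyllithium–epoxide coupling; C3 from a catalytic asymmetric acetate aldol on a prenol-derived enal.
4. Ring order: oxirane (step 9), γ-lactone as butenolide (step 11), ten-membered carbocycle (step 14).

Key step: step 14

Remark (assumption): metal alkoxides and aldolates that are only protonated on aqueous work-up are not numbered; in step 3 the catalyst enantiomer is taken to be the one that directs Re-face addition (3R).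

## Route

Step 1
Reactants: 1 3-methylbut-2-en-1-ol (prenol)
Product: 2 4-methoxybenzyl prenyl ether
Conditions: NaH, PMBCl, Bu4NI (cat.), THF, 0 °C → rt
Reagents that add atoms: 4-methoxybenzyl chloride COc1ccc(CCl)cc1
Why: Williamson etherification of the primary allylic alkoxide; no stereocentre is involved.

Step 2
Reactants: 2 4-methoxybenzyl prenyl ether
Product: 3 (E)-4-(4-methoxybenzyloxy)-2-methylbut-2-enal
Conditions: SeO2 (1.2 equiv), 1,4-dioxane, 80 °C
Reagents that add atoms: selenium dioxide O=[Se]=O
Why: Riley allylic oxidation (ene reaction, then [2,3]-shift) attacks the methyl trans to the CH2O chain and should give the (E)-enal, which fixes the C4=C5 geometry.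

Step 3
Reactants: 3 (E)-4-(4-methoxybenzyloxy)-2-methylbut-2-enal; 4 tert-butyl(1-methoxyvinyloxy)dimethylsilane
Product: 5 methyl (3R,4E)-3-hydroxy-6-(4-methoxybenzyloxy)-4-methylhex-4-enoate
Conditions: SiCl4 (1.1 equiv), chiral 2,2'-binaphthyldiamine-derived bisphosphoramide (5 mol %, Re-face-selective enantiomer), i-Pr2NEt (10 mol %), CH2Cl2, −78 °C; aq. NaHCO3
Reagents that add atoms: none
Why: Lewis-base-catalysed, SiCl4-mediated Mukaiyama acetate aldol addition, a reaction type established for conjugated aldehydes; the chiral silicon cation shields the Si face, so C3 should form as 3R.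

Step 4
Reactants: 5 methyl (3R,4E)-3-hydroxy-6-(4-methoxybenzyloxy)-4-methylhex-4-enoate
Product: 6 methyl (3R,4E)-3-(tert-butyldimethylsilyloxy)-6-(4-methoxybenzyloxy)-4-methylhex-4-enoate
Conditions: TBSCl, imidazole, DMF, rt
Reagents that add atoms: tert-butyldimethylsilyl chloride CC(C)(C)[Si](C)(C)Cl
Why: Standard O-silylation of the secondary allylic alcohol; the C3–O bond is not broken.

Step 5
Reactants: 6 methyl (3R,4E)-3-(tert-butyldimethylsilyloxy)-6-(4-methoxybenzyloxy)-4-methylhex-4-enoate
Product: 7 (3R,4E)-3-(tert-butyldimethylsilyloxy)-6-(4-methoxybenzyloxy)-4-methylhex-4-enal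
Conditions: DIBAL-H (1.1 equiv), CH2Cl2, −78 °C; Rochelle salt
Reagents that add atoms: none
Why: DIBAL-H partial reduction of the methyl ester stops at the aluminium hemiacetal at −78 °C and releases the aldehyde (C1) on work-up.

Step 6
Reactants: 7 (3R,4E)-3-(tert-butyldimethylsilyloxy)-6-(4-methoxybenzyloxy)-4-methylhex-4-enal; 8 ethyltriphenylphosphonium iodide
Product: 9 (2Z,5R,6E)-5-(tert-butyldimethylsilyloxy)-2-iodo-8-(4-methoxybenzyloxy)-6-methylocta-2,6-diene
Conditions: 8, n-BuLi, THF, rt; I2, −78 °C; NaHMDS, −20 °C; then 7, −78 → −20 °C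
Reagents that add atoms: iodine II
Why: Stork–Zhao-type Wittig olefination with the α-iodoethylidene ylide should give the (Z)-2-iodoalk-2-ene (iodine cis to C2) under kinetic control, which fixes the C1=C10 geometry.

Step 7
Reactants: 9 (2Z,5R,6E)-vinyl iodide; 10 (S)-epichlorohydrin
Product: 12 (2S,4Z,7R,8E)-7-(tert-butyldimethylsilyloxy)-1-chloro-10-(4-methoxybenzyloxy)-4,8-dimethyldeca-4,8-dien-2-ol, via alkenyllithium 11 (not isolated)
Conditions: t-BuLi (2.1 equiv), Et2O, −78 °C; then 10, BF3·OEt2, −78 °C
Reagents that add atoms: none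
Why: Iodine–lithium exchange retains the alkene geometry and the BF3-activated epoxide is opened by SN2 at its CH2 terminus (C9), so the stereocentre of (S)-epichlorohydrin is carried over untouched as 8S.

Step 8
Reactants: 12 (2S,4Z,7R,8E)-chlorohydrin
Product: 14 (3S,5Z,8R,9E)-8-(tert-butyldimethylsilyloxy)-11-(4-methoxybenzyloxy)-5,9-dimethylundeca-1,5,9-trien-3-ol, via terminal epoxide 13 (not isolated)
Conditions: Me3S+ I− (4 equiv), n-BuLi (3.8 equiv), THF, −10 °C → rt
Reagents that add atoms: trimethylsulfonium iodide C[S+](C)C.[I-]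
Why: Excess dimethylsulfonium methylide first closes the chlorohydrin to the terminal epoxide (intramolecular Williamson) and then opens it at CH2 and loses Me2S (Corey–Chaykovsky-type epoxide-to-allylic-alcohol homologation); C8 is not touched.

Step 9
Reactants: 14 (3S,5Z,8R,9E)-trienol
Product: 15 (3S,5S,6R,8R,9E)-8-(tert-butyldimethylsilyloxy)-5,6-epoxy-11-(4-methoxybenzyloxy)-5,9-dimethylundeca-1,9-dien-3-ol (the (1R,10S) cis-oxirane)
Conditions: D-fructose-derived Shi ketone (30 mol %), Oxone, K2CO3, Bu4NHSO4, MeCN/DMM–aq. buffer (pH 10.5), 0 °C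
Reagents that add atoms: potassium peroxymonosulfate (Oxone) [K+].[O-]S(=O)(=O)OO
Why: Shi asymmetric epoxidation; the electrophilic chiral dioxirane should attack the most electron-rich alkene (C1=C10; C4=C5 is deactivated by two allylic C–O bonds and the vinyl group is monosubstituted) through the spiro transition state, which for this trisubstituted alkene gives the (1R,10S) cis-oxirane by reagent control.

Step 10
Reactants: 15 (1R,10S)-epoxy alcohol; 16 2-(bromomethyl)acrylic acid
Product: 17 2-(bromomethyl)acrylate ester of 15 at O8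
Conditions: DCC, DMAP (5 mol %), CH2Cl2, −10 → 0 °C
Reagents that add atoms: none
Why: Steglich esterification acylates the secondary allylic alcohol with retention at C8; low temperature and catalytic DMAP limit SN2' attack on the bromomethylacrylate.

Step 11
Reactants: 17 2-(bromomethyl)acrylate ester
Product: 18 (5S)-3-(bromomethyl)-5-substituted furan-2(5H)-one (butenolide, PMB ether at O6)
Conditions: Grubbs second-generation catalyst (10 mol %), CH2Cl2 (5 mM), 40 °C
Reagents that add atoms: none
Why: Ring-closing metathesis between the terminal vinyl group and the 1,1-disubstituted acrylate should give the α-substituted butenolide with loss of ethene; the trisubstituted C4=C5 alkene does not engage.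

Step 12
Reactants: 18 butenolide PMB ether
Product: 19 butenolide allylic alcohol (free C6–OH)
Conditions: DDQ, CH2Cl2/pH 7 buffer, 0 °C
Reagents that add atoms: none
Why: Oxidative PMB cleavage (benzylic hydride abstraction, then hydrolysis) under buffered conditions that the oxirane, silyl ether and allylic bromide tolerate.

Step 13
Reactants: 19 butenolide allylic alcohol
Product: 20 (E)-enal bromomethylbutenolide (cyclisation precursor)
Conditions: MnO2, CH2Cl2, rt
Reagents that add atoms: none
Why: MnO2 oxidation of the primary allylic alcohol to the (E)-enal under neutral heterogeneous conditions.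

Step 14
Reactants: 20 (E)-enal bromomethylbutenolide
Product: 22 macrocyclic 6R-alcohol (3-O-TBS-6-epi-deacyl target), via allylchromium(III) species 21 (not isolated)
Conditions: CrCl2 (8 equiv), THF, rt, slow addition of 20 (final 2 mM)
Reagents that add atoms: none
Why: Two equivalents of Cr(II) reduce the allylic C13–Br bond of 20 to the σ-allylchromium(III) species 21, whose γ-carbon C7 adds to the Cr-bound aldehyde carbon C6 through a closed six-membered Zimmerman–Traxler transition state (intramolecular Nozaki–Hiyama–Kishi/Barbier allylation), with transposition of C7=C11 to the exocyclic C11=C13 methylene. The closest known reactions are Cr(II)-mediated macrocyclising allylations of 2-(bromomethyl)alk-2-enoates onto aldehydes that give ten-membered germacranolide rings, and Cr- or Zn-mediated allylations of aldehydes with 3-(bromomethyl)furan-2(5H)-ones. The ten-membered carbocycle closes by C6–C7 bond formation in a 10-exo-trig mode at the carbonyl (the oxygen stays outside the ring), while the pre-formed oxirane and lactone are untouched. C7 is controlled by C8: the enal can reach C7 only anti to the C8–C9 bond with a staggered C6–C7–C8–C9 torsion (syn attack would need an eclipsed one), which gives the trans ring fusion; C6 is expected mainly as 6R from the chair with C8 pseudo-equatorial (fixed by the butenolide ring) and the s-trans enal residue equatorial, and this centre is corrected in steps 15–16. The step needs γ- over α-attack (secured by the closed transition state; α-attack would give a twelve-membered ring), 1,2- over 1,4-addition to the enal (intrinsic to allylchromium reagents), cyclisation over oligomerisation (slow addition, ≤2 mM) and survival of the trisubstituted oxirane (neutral, weakly Lewis-acidic Cr(III) in THF).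

Step 15
Reactants: 22 macrocyclic 6R-alcohol
Product: 23 macrocyclic C6 ketone
Conditions: Dess–Martin periodinane, NaHCO3, CH2Cl2, 0 °C
Reagents that add atoms: none
Why: Dess–Martin oxidation of the allylic alcohol under buffered, non-basic conditions should convert either C6 epimer into the one ketone without enolising C7.

Step 16
Reactants: 23 macrocyclic C6 ketone
Product: 24 macrocyclic 6S-alcohol (3-O-TBS-deacyl target)
Conditions: NaBH4, CeCl3·7H2O, MeOH/THF, −78 °C
Reagents that add atoms: none
Why: Luche 1,2-reduction; hydride should add to the exposed peripheral face of the C6 carbonyl, the face turned away from C4 and its methyl C15, so the new hydroxyl ends syn to C15 (6S), while C7 and the α-methylene lactone are untouched at −78 °C.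

Step 17
Reactants: 24 macrocyclic 6S-alcohol; 25 isobutyric anhydride
Product: 26 3-O-TBS target (6-O-isobutyrate)
Conditions: Et3N, DMAP (cat.), CH2Cl2, 0 °C → rt
Reagents that add atoms: none
Why: DMAP-catalysed acylation of the secondary alcohol with retention at C6.

Step 18
Reactants: 26 3-O-TBS target
Product: 27 target (CNP0114243.1)
Conditions: TBAF/AcOH (1:1), THF, 0 °C → rt
Reagents that add atoms: none
Why: Acetic-acid-buffered fluoride desilylation should leave the α-methylene lactone, the ester and the oxirane intact, and acyl migration from O6 to O3 is impossible across the E-alkene.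

## Compound list

1 | 3-methylbut-2-en-1-ol (prenol) | CC(C)=CCO | starting material
2 | 4-methoxybenzyl prenyl ether | COc1ccc(COCC=C(C)C)cc1 | intermediate
3 | (E)-4-(4-methoxybenzyloxy)-2-methylbut-2-enal | COc1ccc(COC/C=C(C)/C=O)cc1 | intermediate
4 | tert-butyl(1-methoxyvinyloxy)dimethylsilane | C=C(OC)O[Si](C)(C)C(C)(C)C | starting material
5 | methyl (3R,4E)-3-hydroxy-6-(4-methoxybenzyloxy)-4-methylhex-4-enoate | COc1ccc(COC/C=C(C)/[C@H](O)CC(=O)OC)cc1 | intermediate
6 | methyl (3R,4E)-3-(tert-butyldimethylsilyloxy)-6-(4-methoxybenzyloxy)-4-methylhex-4-enoate | COc1ccc(COC/C=C(C)/[C@H](O[Si](C)(C)C(C)(C)C)CC(=O)OC)cc1 | intermediate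
7 | (3R,4E)-3-(tert-butyldimethylsilyloxy)-6-(4-methoxybenzyloxy)-4-methylhex-4-enal | COc1ccc(COC/C=C(C)/[C@H](O[Si](C)(C)C(C)(C)C)CC=O)cc1 | intermediate
8 | ethyltriphenylphosphonium iodide | CC[P+](c1ccccc1)(c1ccccc1)c1ccccc1.[I-] | starting material
9 | (2Z,5R,6E)-5-(tert-butyldimethylsilyloxy)-2-iodo-8-(4-methoxybenzyloxy)-6-methylocta-2,6-diene | COc1ccc(COC/C=C(C)/[C@H](O[Si](C)(C)C(C)(C)C)C/C=C(/C)I)cc1 | intermediate
10 | (S)-epichlorohydrin | ClC[C@@H]1CO1 | starting material
11 | alkenyllithium from 9 (C10–Li, Z retained) | COc1ccc(COC/C=C(C)/[C@H](O[Si](C)(C)C(C)(C)C)C/C=C(/C)[Li])cc1 | intermediate (not isolated)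
12 | (2S,4Z,7R,8E)-7-(tert-butyldimethylsilyloxy)-1-chloro-10-(4-methoxybenzyloxy)-4,8-dimethyldeca-4,8-dien-2-ol | COc1ccc(COC/C=C(C)/[C@H](O[Si](C)(C)C(C)(C)C)C/C=C(/C)C[C@H](O)CCl)cc1 | intermediate
13 | terminal (S)-epoxide from 12 (C7–C8 oxirane) | COc1ccc(COC/C=C(C)/[C@H](O[Si](C)(C)C(C)(C)C)C/C=C(/C)C[C@H]2CO2)cc1 | intermediate (not isolated)
14 | (3S,5Z,8R,9E)-8-(tert-butyldimethylsilyloxy)-11-(4-methoxybenzyloxy)-5,9-dimethylundeca-1,5,9-trien-3-ol | COc1ccc(COC/C=C(C)/[C@H](O[Si](C)(C)C(C)(C)C)C/C=C(/C)C[C@H](O)C=C)cc1 | intermediate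
15 | (3S,5S,6R,8R,9E)-8-(tert-butyldimethylsilyloxy)-5,6-epoxy-11-(4-methoxybenzyloxy)-5,9-dimethylundeca-1,9-dien-3-ol | COc1ccc(COC/C=C(C)/[C@H](O[Si](C)(C)C(C)(C)C)C[C@H]2O[C@@]2(C)C[C@H](O)C=C)cc1 | intermediate
16 | 2-(bromomethyl)acrylic acid | OC(=O)C(=C)CBr | starting material
17 | 2-(bromomethyl)acrylate ester of 15 at O8 | COc1ccc(COC/C=C(C)/[C@H](O[Si](C)(C)C(C)(C)C)C[C@H]2O[C@@]2(C)C[C@H](OC(=O)C(=C)CBr)C=C)cc1 | intermediate
18 | (5S)-3-(bromomethyl)butenolide, PMB ether at O6 | COc1ccc(COC/C=C(C)/[C@H](O[Si](C)(C)C(C)(C)C)C[C@H]2O[C@@]2(C)C[C@@H]3OC(=O)C(CBr)=C3)cc1 | intermediate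
19 | butenolide allylic alcohol (free C6–OH) | OC/C=C(C)/[C@H](O[Si](C)(C)C(C)(C)C)C[C@H]1O[C@@]1(C)C[C@@H]2OC(=O)C(CBr)=C2 | intermediate
20 | (E)-enal bromomethylbutenolide (cyclisation precursor) | O=C/C=C(C)/[C@H](O[Si](C)(C)C(C)(C)C)C[C@H]1O[C@@]1(C)C[C@@H]2OC(=O)C(CBr)=C2 | intermediate
21 | allylchromium(III) species from 20 | O=C/C=C(C)/[C@H](O[Si](C)(C)C(C)(C)C)C[C@H]1O[C@@]1(C)C[C@@H]2OC(=O)C(C[Cr](Cl)Cl)=C2 | intermediate (not isolated)
22 | macrocyclic 6R-alcohol (3-O-TBS-6-epi-deacyl target; trans-fused α-methylene lactone) | C=C1C(=O)O[C@H]2C[C@]3(C)O[C@@H]3C[C@@H](O[Si](C)(C)C(C)(C)C)/C(C)=C/[C@@H](O)[C@H]12 | intermediate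
23 | macrocyclic C6 ketone | C=C1C(=O)O[C@H]2C[C@]3(C)O[C@@H]3C[C@@H](O[Si](C)(C)C(C)(C)C)/C(C)=C/C(=O)[C@H]12 | intermediate
24 | macrocyclic 6S-alcohol (3-O-TBS-deacyl target) | C=C1C(=O)O[C@H]2C[C@]3(C)O[C@@H]3C[C@@H](O[Si](C)(C)C(C)(C)C)/C(C)=C/[C@H](O)[C@H]12 | intermediate
25 | isobutyric anhydride | CC(C)C(=O)OC(=O)C(C)C | starting material
26 | 3-O-TBS target (6-O-isobutyrate) | C=C1C(=O)O[C@H]2C[C@]3(C)O[C@@H]3C[C@@H](O[Si](C)(C)C(C)(C)C)/C(C)=C/[C@H](OC(=O)C(C)C)[C@H]12 | intermediate
27 | CNP0114243.1 | C=C1C(=O)O[C@H]2C[C@]3(C)O[C@@H]3C[C@@H](O)/C(C)=C/[C@H](OC(=O)C(C)C)[C@H]12 | target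

## Step count and risks

Total steps: 18. Longest linear sequence: 18 (1 → 27).

**Step 14 (macrocyclisation).** Intermolecular allylation (oligomerisation) or protonation of the allylchromium may outrun the entropically demanding ten-membered closure, and Cr(III) may assist opening of the trisubstituted oxirane. The fallback replaces the reductive Barbier process by a thermal, metal-free allylboration of an isolated allylboronate. It sets out from 19: Pd-catalysed Miyaura-type borylation of the allylic bromide (Pd2(dba)3, bis(pinacolato)diboron, THF, 50 °C) should give the primary allyl pinacol boronate F1. MnO2 oxidation then gives the enal allylboronate F2. Heating F2 in toluene (80 °C, 2 mM) should close the ring through the same closed chair to the cyclic borate F3, and triethanolamine work-up returns the route at 22.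

**Step 16 (C6 reduction).** Hydride may be delivered to the wrong face of the C6 carbonyl, and at the β,γ-unsaturated ketone stage (23) the C11=C13 double bond may migrate into conjugation, with epimerisation at C7. The fallback avoids the ketone. It sets out from 22 (the step-14 product, or material returned by a mis-selective reduction): Mitsunobu esterification with isobutyric acid (PPh3, DIAD, toluene, 0 °C → rt) inverts C6 by SN2 and gives 26 directly. Backside access to C6 in the ring is hindered, so this is the weaker of the three fallbacks. It makes no compound outside the list (F0).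

**Step 9 (epoxidation).** The dioxirane may discriminate poorly between the faces of the Z-trisubstituted C1=C10 alkene, or epoxidise C4=C5 competitively. The fallback switches to hydroxyl-directed, metal-catalysed asymmetric epoxidation one stage earlier. It sets out from 12: Hf(Ot-Bu)4 with a chiral bishydroxamic acid ligand and cumene hydroperoxide (toluene, 0 °C) uses the homoallylic C8–OH to deliver oxygen to C1=C10 only, and should give the epoxy chlorohydrin F4. The sulfonium ylide conditions of step 8 then convert F4, through the bis-epoxide F5 (not isolated, only the terminal oxirane reacts), into 15.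

Further compounds
F1 | step 14 | allyl pinacol boronate of 19 (C13–Bpin, free C6–OH) | OC/C=C(C)/[C@H](O[Si](C)(C)C(C)(C)C)C[C@H]1O[C@@]1(C)C[C@@H]2OC(=O)C(CB3OC(C)(C)C(C)(C)O3)=C2
F2 | step 14 | enal allyl pinacol boronate | O=C/C=C(C)/[C@H](O[Si](C)(C)C(C)(C)C)C[C@H]1O[C@@]1(C)C[C@@H]2OC(=O)C(CB3OC(C)(C)C(C)(C)O3)=C2
F3 | step 14 | O6-pinacolboryl ether of 22 | C=C1C(=O)O[C@H]2C[C@]3(C)O[C@@H]3C[C@@H](O[Si](C)(C)C(C)(C)C)/C(C)=C/[C@@H](OB4OC(C)(C)C(C)(C)O4)[C@H]12
F0 | step 16 | none | none
F4 | step 9 | (1R,10S)-epoxy chlorohydrin from 12 | COc1ccc(COC/C=C(C)/[C@H](O[Si](C)(C)C(C)(C)C)C[C@H]2O[C@@]2(C)C[C@H](O)CCl)cc1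
F5 | step 9 | bis-epoxide (trisubstituted oxirane plus terminal C7–C8 oxirane) | COc1ccc(COC/C=C(C)/[C@H](O[Si](C)(C)C(C)(C)C)C[C@H]2O[C@@]2(C)C[C@H]3CO3)cc1
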